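**Plan**

Ring numbering used below: cyclohex-2-en-1-one with C1 = carbonyl, C2=C3, C4 (OMe), C5 (CH2), C6 (quaternary).
Retrosynthesis: the acetate and the silyl ether go first; the C6–allyl bond is cut next, back to the allyl ester of a cyclic β-ketoester; the ring is then cut at C2=C3 and C5–C6 in one stroke; the side chain is cut last at the benzylic C–C bond.
Enabling feature: C1 is a ketone whose two α-carbons, C2 and C6, are bridged by the three-carbon unit C3–C4(OMe)–C5. The ring is therefore the sum of a C2–C1(=O)–C6 bis-nucleophile (an α-substituted acetoacetate, C6 activated by the ester, C2 its methyl group) and the bis-electrophile 2-methoxyacrolein, joined by a [3+3] Michael/aldol condensation.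
Forward order: side chain first (crotylation, alkene to allyl ester, C-acetylation), then the six-membered ring in one operation, then transfer of the allyl group from the ester oxygen to C6, then desilylation and acetylation.
Stereochemistry: the two side-chain centres come from a reagent-controlled Brown (E)-crotylation; C4 from catalyst-controlled protonation inside the annulation; C6 from a stereoconvergent decarboxylative allylation, in which both C6 epimers pass through one planar enolate that is allylated trans to the C4 methoxy group and anti to the large arm of the exocyclic stereocentre, with a matched ligand.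

Key step: step 8

The enantiomer of the diamine salt used in step 8 is the one that delivers the proton to the enamine face that gives 4R.

**Route**

Step 1
Reactants: 1 3,4,5-trimethoxybenzaldehyde
Product: 3 (1S,2S)-2-methyl-1-(3,4,5-trimethoxyphenyl)but-3-en-1-ol, via diisopinocampheylborinate ester 2 (not isolated)
Conditions: (E)-but-2-ene, n-BuLi, KOt-Bu, THF, −45 °C; (−)-Ipc2BOMe, −78 °C; BF3·OEt2; 1, −78 °C; then NaOH, H2O2, 0 °C to rt
Reagents that add atoms: (E)-but-2-ene, C/C=C/C
Why: Brown crotylation, in which the (E)-crotylborane adds through a closed chair transition state so that the E geometry gives the anti relationship and the isopinocampheyl groups derived from (+)-α-pinene direct attack to the Si face of the aldehyde, which should give the (1S,2S) alcohol after oxidative work-up.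

Step 2
Reactants: 3 (1S,2S)-2-methyl-1-(3,4,5-trimethoxyphenyl)but-3-en-1-ol
Product: 4 tert-butyldimethyl{[(1S,2S)-2-methyl-1-(3,4,5-trimethoxyphenyl)but-3-en-1-yl]oxy}silane
Conditions: t-BuMe2SiOSO2CF3, 2,6-lutidine, CH2Cl2, 0 °C
Reagents that add atoms: tert-butyldimethylsilyl trifluoromethanesulfonate, CC(C)(C)[Si](C)(C)OS(=O)(=O)C(F)(F)F
Why: Silylation of the secondary benzylic alcohol with a silyl triflate and a hindered pyridine base gives an ether that should survive the enolate, amine and palladium steps and later serves as the large group that biases C6.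

Step 3
Reactants: 4 tert-butyldimethyl{[(1S,2S)-2-methyl-1-(3,4,5-trimethoxyphenyl)but-3-en-1-yl]oxy}silane
Product: 6 (3S,4S)-4-{[tert-butyl(dimethyl)silyl]oxy}-3-methyl-4-(3,4,5-trimethoxyphenyl)butan-1-ol, via B-alkyl-9-borabicyclononane 5 (not isolated)
Conditions: 9-borabicyclo[3.3.1]nonane, THF, 0 °C to rt; then NaOH, H2O2, 0 °C
Reagents that add atoms: hydrogen peroxide, OO
Why: Anti-Markovnikov hydroboration–oxidation of the terminal alkene with a bulky dialkylborane places the hydroxyl on the terminal carbon and touches no stereocentre.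

Step 4
Reactants: 6 (3S,4S)-4-{[tert-butyl(dimethyl)silyl]oxy}-3-methyl-4-(3,4,5-trimethoxyphenyl)butan-1-ol
Product: 7 (3S,4S)-4-{[tert-butyl(dimethyl)silyl]oxy}-3-methyl-4-(3,4,5-trimethoxyphenyl)butanoic acid
Conditions: (2,2,6,6-tetramethylpiperidin-1-yl)oxyl (10 mol %), PhI(OAc)2, MeCN/H2O, rt
Reagents that add atoms: water, O
Why: Nitroxyl-catalysed oxidation of the primary alcohol through the aldehyde hydrate to the carboxylic acid, under conditions that should leave the silyl ether and the electron-rich arene untouched.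

Step 5
Reactants: 7 (3S,4S)-4-{[tert-butyl(dimethyl)silyl]oxy}-3-methyl-4-(3,4,5-trimethoxyphenyl)butanoic acid
Product: 8 allyl (3S,4S)-4-{[tert-butyl(dimethyl)silyl]oxy}-3-methyl-4-(3,4,5-trimethoxyphenyl)butanoate
Conditions: allyl bromide, K2CO3, DMF, rt
Reagents that add atoms: allyl bromide, C=CCBr
Why: Carboxylate O-alkylation (SN2) installs the allyl ester that later acts both as the activating group for the annulation and as the source of the C6 allyl group.

Step 6
Reactants: 8 allyl (3S,4S)-4-{[tert-butyl(dimethyl)silyl]oxy}-3-methyl-4-(3,4,5-trimethoxyphenyl)butanoate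
Product: 9 allyl (3S,4S)-2-acetyl-4-{[tert-butyl(dimethyl)silyl]oxy}-3-methyl-4-(3,4,5-trimethoxyphenyl)butanoate (both C2 epimers)
Conditions: LiN(i-Pr)2, THF, −78 °C; MeC(O)N(OMe)Me, −78 to −30 °C; aq. NH4Cl
Reagents that add atoms: N-methoxy-N-methylacetamide, CC(=O)N(C)OC
Why: Crossed Claisen-type C-acylation of the ester lithium enolate with a Weinreb amide, whose chelated tetrahedral adduct should prevent over-addition and proton exchange, gives the β-ketoester with a deliberately uncontrolled, epimerisable α-carbon.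

Step 7
Reactants: 10 methoxyacetaldehyde
Product: 11 2-methoxyprop-2-enal (2-methoxyacrolein)
Conditions: aq. CH2O, pyrrolidine (10 mol %), propanoic acid (10 mol %), i-PrOH, 45 °C; used as a solution
Reagents that add atoms: formaldehyde, C=O
Why: Amine-catalysed Mannich condensation with formaldehyde followed by β-elimination of the amine (α-methylenation of an aldehyde) should give the volatile enal, which is used without storage.

Step 8
Reactants: 9 allyl (3S,4S)-2-acetyl-4-{[tert-butyl(dimethyl)silyl]oxy}-3-methyl-4-(3,4,5-trimethoxyphenyl)butanoate (both C2 epimers); 11 2-methoxyprop-2-enal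
Product: 13 allyl (5R)-1-[(1S,2S)-1-{[tert-butyl(dimethyl)silyl]oxy}-1-(3,4,5-trimethoxyphenyl)propan-2-yl]-5-methoxy-2-oxocyclohex-3-ene-1-carboxylate (both C1 epimers), via keto aldehyde Michael adduct 12 (not isolated)
Conditions: 11 (1.5 equiv), N1,N1-diethyl-3,3-dimethylbutane-1,2-diamine trifluoromethanesulfonate (20 mol %) of the handedness that delivers (5R)-13, CHCl3, 25 °C, then 40 °C
Reagents that add atoms: none
Why: Proposed new method: the primary amine of the catalyst condenses with 11 to an iminium ion, the enol of 9 adds through its doubly activated α-carbon to the CH2 terminus (Michael addition, new C5–C6 bond), and the 2-methoxy enamine that results is protonated on one face by the adjacent ammonium group, which gives 12 with C4 set under catalyst control. The methyl ketone of 12 then closes onto the aldehyde carbon, still activated as iminium ion, in a 6-(enolendo)-exo-trig aldol (Mannich) step, and β-elimination of the amine gives the C2=C3 bond and frees the catalyst. The closest known reaction types are the amine-catalysed Michael/aldol-condensation [3+3] annulation of β-ketoesters with enals and the primary-amine-catalysed conjugate addition with enantioselective protonation of α-substituted acroleins, which have not been combined in one operation on an α-alkoxy acrolein. The ester secures the regiochemistry, since it makes the substituted α-carbon the only soft nucleophile for the Michael step and leaves the methyl group as the only enolisable site for the ring closure. The quaternary carbon C6 is formed as both epimers on purpose because it is planarised again in step 9, so the one selectivity the step needs is the facial sense of the C4 protonation, and the crowded C1 carbonyl of 13 should keep the amine from forming the dienamine that could epimerise C4.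

Step 9
Reactants: 13 allyl (5R)-1-[(1S,2S)-1-{[tert-butyl(dimethyl)silyl]oxy}-1-(3,4,5-trimethoxyphenyl)propan-2-yl]-5-methoxy-2-oxocyclohex-3-ene-1-carboxylate (both C1 epimers)
Product: 14 (4R,6R)-6-[(1S,2S)-1-{[tert-butyl(dimethyl)silyl]oxy}-1-(3,4,5-trimethoxyphenyl)propan-2-yl]-4-methoxy-6-(prop-2-en-1-yl)cyclohex-2-en-1-one
Conditions: Pd2(dba)3 (5 mol %), (S)-4-tert-butyl-2-[2-(diphenylphosphanyl)phenyl]-4,5-dihydro-1,3-oxazole (12.5 mol %), toluene, 30 °C
Reagents that add atoms: none
Why: Decarboxylative allylic alkylation (Tsuji type) with a zerovalent palladium–phosphinooxazoline catalyst, in which ionisation of the allyl ester and loss of CO2 give one planar cross-conjugated enolate from both C6 epimers of 13, and C–C bond formation at C6 should occur trans to the C4 methoxy group and anti to the CH(OSi)Ar arm of the exocyclic stereocentre (its C–H bond lying in the enolate plane to relieve allylic strain), the same sense that the (S)-ligand favours in the formation of 2-alkyl-2-allylcyclohexanones, so that 6R is set.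

Step 10
Reactants: 14 (4R,6R)-6-[(1S,2S)-1-{[tert-butyl(dimethyl)silyl]oxy}-1-(3,4,5-trimethoxyphenyl)propan-2-yl]-4-methoxy-6-(prop-2-en-1-yl)cyclohex-2-en-1-one
Product: 15 (4R,6R)-6-[(1S,2S)-1-hydroxy-1-(3,4,5-trimethoxyphenyl)propan-2-yl]-4-methoxy-6-(prop-2-en-1-yl)cyclohex-2-en-1-one
Conditions: HF·pyridine, pyridine, THF, 0 °C to rt
Reagents that add atoms: none
Why: Fluoride cleavage of the silyl ether under buffered, non-basic conditions, chosen so that C4, whose hydrogen is the only enolisable one of the γ-methoxy enone, should not epimerise.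

Step 11
Reactants: 15 (4R,6R)-6-[(1S,2S)-1-hydroxy-1-(3,4,5-trimethoxyphenyl)propan-2-yl]-4-methoxy-6-(prop-2-en-1-yl)cyclohex-2-en-1-one
Product: 16 (1S,2S)-2-[(1R,5R)-5-methoxy-2-oxo-1-(prop-2-en-1-yl)cyclohex-3-en-1-yl]-1-(3,4,5-trimethoxyphenyl)propyl acetate
Conditions: Ac2O, pyridine, 4-(dimethylamino)pyridine (5 mol %), CH2Cl2, rt
Reagents that add atoms: acetic anhydride, CC(=O)OC(C)=O
Why: Nucleophile-catalysed acetylation of the secondary benzylic alcohol should give the target without affecting the enone or any stereocentre.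

**Compound list**

1 | 3,4,5-trimethoxybenzaldehyde | COc1cc(C=O)cc(OC)c1OC | starting material
2 | (1S,2S)-2-methyl-1-(3,4,5-trimethoxyphenyl)but-3-en-1-yl diisopinocampheylborinate (isopinocampheyl groups from (+)-α-pinene; not isolated) | C=C[C@H](C)[C@H](OB([C@@H]1C[C@@H]2C[C@H]([C@H]1C)C2(C)C)[C@@H]1C[C@@H]2C[C@H]([C@H]1C)C2(C)C)c1cc(OC)c(OC)c(OC)c1 | intermediate
3 | (1S,2S)-2-methyl-1-(3,4,5-trimethoxyphenyl)but-3-en-1-ol | C=C[C@H](C)[C@H](O)c1cc(OC)c(OC)c(OC)c1 | intermediate
4 | tert-butyldimethyl{[(1S,2S)-2-methyl-1-(3,4,5-trimethoxyphenyl)but-3-en-1-yl]oxy}silane | C=C[C@H](C)[C@H](O[Si](C)(C)C(C)(C)C)c1cc(OC)c(OC)c(OC)c1 | intermediate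
5 | 9-[(3S,4S)-4-{[tert-butyl(dimethyl)silyl]oxy}-3-methyl-4-(3,4,5-trimethoxyphenyl)butyl]-9-borabicyclo[3.3.1]nonane (not isolated) | B1(CC[C@H](C)[C@H](O[Si](C)(C)C(C)(C)C)c2cc(OC)c(OC)c(OC)c2)C3CCCC1CCC3 | intermediate
6 | (3S,4S)-4-{[tert-butyl(dimethyl)silyl]oxy}-3-methyl-4-(3,4,5-trimethoxyphenyl)butan-1-ol | OCC[C@H](C)[C@H](O[Si](C)(C)C(C)(C)C)c1cc(OC)c(OC)c(OC)c1 | intermediate
7 | (3S,4S)-4-{[tert-butyl(dimethyl)silyl]oxy}-3-methyl-4-(3,4,5-trimethoxyphenyl)butanoic acid | OC(=O)C[C@H](C)[C@H](O[Si](C)(C)C(C)(C)C)c1cc(OC)c(OC)c(OC)c1 | intermediate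
8 | allyl (3S,4S)-4-{[tert-butyl(dimethyl)silyl]oxy}-3-methyl-4-(3,4,5-trimethoxyphenyl)butanoate | C=CCOC(=O)C[C@H](C)[C@H](O[Si](C)(C)C(C)(C)C)c1cc(OC)c(OC)c(OC)c1 | intermediate
9 | allyl (3S,4S)-2-acetyl-4-{[tert-butyl(dimethyl)silyl]oxy}-3-methyl-4-(3,4,5-trimethoxyphenyl)butanoate (both C2 epimers) | C=CCOC(=O)C(C(C)=O)[C@H](C)[C@H](O[Si](C)(C)C(C)(C)C)c1cc(OC)c(OC)c(OC)c1 | intermediate
10 | methoxyacetaldehyde | COCC=O | starting material
11 | 2-methoxyprop-2-enal (2-methoxyacrolein) | C=C(OC)C=O | intermediate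
12 | allyl (3S,4S)-2-acetyl-4-{[tert-butyl(dimethyl)silyl]oxy}-2-[(2R)-2-methoxy-3-oxopropyl]-3-methyl-4-(3,4,5-trimethoxyphenyl)butanoate (both C2 epimers; not isolated) | C=CCOC(=O)C(C(C)=O)(C[C@@H](OC)C=O)[C@H](C)[C@H](O[Si](C)(C)C(C)(C)C)c1cc(OC)c(OC)c(OC)c1 | intermediate
13 | allyl (5R)-1-[(1S,2S)-1-{[tert-butyl(dimethyl)silyl]oxy}-1-(3,4,5-trimethoxyphenyl)propan-2-yl]-5-methoxy-2-oxocyclohex-3-ene-1-carboxylate (both C1 epimers) | C=CCOC(=O)C1([C@H](C)[C@H](O[Si](C)(C)C(C)(C)C)c2cc(OC)c(OC)c(OC)c2)C[C@@H](OC)C=CC1=O | intermediate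
14 | (4R,6R)-6-[(1S,2S)-1-{[tert-butyl(dimethyl)silyl]oxy}-1-(3,4,5-trimethoxyphenyl)propan-2-yl]-4-methoxy-6-(prop-2-en-1-yl)cyclohex-2-en-1-one | C=CC[C@]1([C@H](C)[C@H](O[Si](C)(C)C(C)(C)C)c2cc(OC)c(OC)c(OC)c2)C[C@@H](OC)C=CC1=O | intermediate
15 | (4R,6R)-6-[(1S,2S)-1-hydroxy-1-(3,4,5-trimethoxyphenyl)propan-2-yl]-4-methoxy-6-(prop-2-en-1-yl)cyclohex-2-en-1-one | C=CC[C@]1([C@H](C)[C@H](O)c2cc(OC)c(OC)c(OC)c2)C[C@@H](OC)C=CC1=O | intermediate
16 | (1S,2S)-2-[(1R,5R)-5-methoxy-2-oxo-1-(prop-2-en-1-yl)cyclohex-3-en-1-yl]-1-(3,4,5-trimethoxyphenyl)propyl acetate | C=CC[C@]1([C@H](C)[C@H](OC(C)=O)c2cc(OC)c(OC)c(OC)c2)C[C@@H](OC)C=CC1=O | target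

**Step count and risks**

Total step count: 11. Longest linear sequence: 10 steps (steps 1–6 and 8–11, from 1 to 16); step 7 is a one-step side branch.

Steps most likely to fail:

Step 8 (proposed new method). Control at C4 may be lost if the α-methoxy iminium ion returns to its enamine before the ring closes. The hindered β-ketoester may also add too slowly, so that the enal polymerises instead. Fallback with known chemistry, setting out from 9: Michael addition to acrolein and acid-mediated aldol condensation (cat. K2CO3, then p-TsOH, toluene, reflux) should give allyl 1-[(1S,2S)-1-{[tert-butyl(dimethyl)silyl]oxy}-1-(3,4,5-trimethoxyphenyl)propan-2-yl]-2-oxocyclohex-3-ene-1-carboxylate F1. γ-Oxidation of the enone (Pd(OH)2 on carbon, t-BuOOH, K2CO3, CH2Cl2) should give the corresponding 2,5-dioxocyclohex-3-ene-1-carboxylate F2. Reagent-controlled reduction of the unhindered C5 carbonyl ((S)-1-methyl-3,3-diphenyltetrahydro-1H,3H-pyrrolo[1,2-c][1,3,2]oxazaborole, catecholborane, toluene, −78 °C, the alkene arm acting as the large group) should give the (5R)-5-hydroxy-2-oxocyclohex-3-ene-1-carboxylate F3. O-Methylation (MeI, Ag2O) comes back to the route at 13.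

Step 9. C–C bond formation at the congested C6 may be slow, so that the palladium enolate is protonated or loses methanol with aromatisation; facial discrimination may also be insufficient. Fallback, setting out from 13: deallylation with decarboxylation (Pd(PPh3)4, HCO2H, Et3N, THF) should give (4R)-6-[(1S,2S)-1-{[tert-butyl(dimethyl)silyl]oxy}-1-(3,4,5-trimethoxyphenyl)propan-2-yl]-4-methoxycyclohex-2-en-1-one F4. Kinetic deprotonation at C6 (LiN(i-Pr)2, THF, −78 °C) and alkylation of the lithium enolate with allyl bromide, expected to enter trans to the C4 methoxy group, comes back to the route at 14.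

Step 6. Addition of the hindered enolate to the amide may be sluggish at the low temperature needed to suppress the [3,3] rearrangement of the allyl ester enolate (Ireland–Claisen). Fallback, setting out from 8: aldol addition of the lithium enolate to acetaldehyde (LiN(i-Pr)2, THF, −78 °C) should give allyl (3S,4S)-4-{[tert-butyl(dimethyl)silyl]oxy}-2-(1-hydroxyethyl)-3-methyl-4-(3,4,5-trimethoxyphenyl)butanoate F5 as a mixture of diastereomers. Oxidation with the Dess–Martin periodinane comes back to the route at 9.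

**Further compounds**

F1 | step 8 | allyl 1-[(1S,2S)-1-{[tert-butyl(dimethyl)silyl]oxy}-1-(3,4,5-trimethoxyphenyl)propan-2-yl]-2-oxocyclohex-3-ene-1-carboxylate (both C1 epimers) | C=CCOC(=O)C1([C@H](C)[C@H](O[Si](C)(C)C(C)(C)C)c2cc(OC)c(OC)c(OC)c2)CCC=CC1=O
F2 | step 8 | allyl 1-[(1S,2S)-1-{[tert-butyl(dimethyl)silyl]oxy}-1-(3,4,5-trimethoxyphenyl)propan-2-yl]-2,5-dioxocyclohex-3-ene-1-carboxylate (both C1 epimers) | C=CCOC(=O)C1([C@H](C)[C@H](O[Si](C)(C)C(C)(C)C)c2cc(OC)c(OC)c(OC)c2)CC(=O)C=CC1=O
F3 | step 8 | allyl (5R)-1-[(1S,2S)-1-{[tert-butyl(dimethyl)silyl]oxy}-1-(3,4,5-trimethoxyphenyl)propan-2-yl]-5-hydroxy-2-oxocyclohex-3-ene-1-carboxylate (both C1 epimers) | C=CCOC(=O)C1([C@H](C)[C@H](O[Si](C)(C)C(C)(C)C)c2cc(OC)c(OC)c(OC)c2)C[C@@H](O)C=CC1=O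
F4 | step 9 | (4R)-6-[(1S,2S)-1-{[tert-butyl(dimethyl)silyl]oxy}-1-(3,4,5-trimethoxyphenyl)propan-2-yl]-4-methoxycyclohex-2-en-1-one (both C6 epimers) | C1([C@H](C)[C@H](O[Si](C)(C)C(C)(C)C)c2cc(OC)c(OC)c(OC)c2)C[C@@H](OC)C=CC1=O
F5 | step 6 | allyl (3S,4S)-4-{[tert-butyl(dimethyl)silyl]oxy}-2-(1-hydroxyethyl)-3-methyl-4-(3,4,5-trimethoxyphenyl)butanoate (mixture of diastereomers at C2 and the carbinol carbon) | C=CCOC(=O)C(C(C)O)[C@H](C)[C@H](O[Si](C)(C)C(C)(C)C)c1cc(OC)c(OC)c(OC)c1
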